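**Assumption:** the SMILES is taken at face value, i.e. (3S,3aR,4R,5R,6S) with a (Z)-2-methylbut-2-enoate (angelate); the ligand antipodes in steps 1 and 3 and in the fallback epoxidation are those that give the configurations drawn, to be fixed by one test run.

**Retrosynthetic overview**
1. Target ⇒ tricyclic cyclopropylcarbinol + angelic acid: a cationic cyclopropylcarbinyl-to-homoallyl ring expansion (six → seven) forms the ring alkene and the angelate C–O bond in one step.
2. Cyclopropylcarbinol ⇒ trans-fused hexahydroindenol (hydroxyl-directed cyclopropanation) ⇒ isopropenyl/vinyl diene (ring-closing metathesis).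
3. Diene ⇒ 2,3-trans cyclopentanone aldol (isopropenyl organocerium addition, selective acetylation).
4. Aldol ⇒ 3-methylcyclopent-2-en-1-one + B2pin2 + (2R)-2-isopropylbut-3-enal (conjugate borylation, aldol, C–B oxidation); aldehyde ⇒ methyl 4-bromocrotonate + iPrMgBr (SN2′).
5. Ring order: cyclopentane (bought) → cyclohexene (metathesis) → cyclopropane → cycloheptene (ring expansion, last step).

**Route**

Step 1
Reactants: 1 methyl (2E)-4-bromobut-2-enoate; 2 isopropylmagnesium bromide
Product: 3 methyl (2R)-2-(propan-2-yl)but-3-enoate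
Conditions: 2 (1.2 equiv), CuBr·SMe2 (1 mol%), Taniaphos (1.2 mol%, the antipode that delivers (2R)-3), CH2Cl2, −78 °C
Reagents that add atoms: none
Why: Copper-catalysed asymmetric allylic alkylation (SN2′): the isopropylcopper species adds at C2 anti to the leaving bromide and moves the alkene to the chain end, and the chiral diphosphine selects the enantioface, which sets the (2R) centre.

Step 2
Reactants: 3 methyl (2R)-2-(propan-2-yl)but-3-enoate
Product: 4 (2R)-2-(propan-2-yl)but-3-enal
Conditions: iBu2AlH (1.05 equiv), CH2Cl2, −78 °C; MeOH, then aq. potassium sodium tartrate (KNaC4H4O6); dried solution used at once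
Reagents that add atoms: none
Why: Partial ester reduction: the aluminium hemiacetal is stable at −78 °C and gives the aldehyde only on quench, and the neutral work-up avoids enolisation, so the α-centre and the β,γ-alkene are kept.

Step 3
Reactants: 5 3-methylcyclopent-2-en-1-one; 4 (2R)-2-(propan-2-yl)but-3-enal
Product: 8 (2R,3S)-3-hydroxy-2-[(1R,2R)-1-hydroxy-2-(propan-2-yl)but-3-en-1-yl]-3-methylcyclopentan-1-one, via boron enolate 6 (not isolated), via boron aldolate 7 (not isolated)
Conditions: B2pin2 (1.05 equiv), [Cu(MeCN)4]PF6 (5 mol%), (R,R)-QuinoxP* (6 mol%), LiOtBu (10 mol%), THF, rt; then 4 (1.3 equiv), −40 → 0 °C; then NaBO3·4H2O, THF/H2O, 0 °C → rt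
Reagents that add atoms: sodium perborate NaBO3, [Na+].[O-]OB=O (oxygen of the tertiary hydroxyl); bis(pinacolato)diboron, CC1(C)OB(OC1(C)C)B1OC(C)(C)C(C)(C)O1 (boron of 6 and 7 only)
Why: Copper-catalysed enantioselective conjugate borylation, boron-enolate aldol and C–B oxidation in one pot: the ligand-bound Cu–Bpin sets the boron-bearing centre (retention on oxidation gives the 3S alcohol), the enol borate 6 reacts with 4 (added only after the enone is consumed) through a closed transition state on the face anti to the boryl group (C2) with the syn preference of enol borates, and Felkin–Anh control by the isopropyl-bearing centre fixes C1′.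

Step 4
Reactants: 8 (2R,3S)-3-hydroxy-2-[(1R,2R)-1-hydroxy-2-(propan-2-yl)but-3-en-1-yl]-3-methylcyclopentan-1-one; 9 isopropenylmagnesium bromide
Product: 10 (1S,2R,3S)-2-[(1R,2R)-1-hydroxy-2-(propan-2-yl)but-3-en-1-yl]-1-methyl-3-(prop-1-en-2-yl)cyclopentane-1,3-diol
Conditions: CeCl3 (4 equiv), CH2=C(CH3)MgBr (4 equiv), THF, −78 → −20 °C; aq. NH4Cl
Reagents that add atoms: none
Why: Organocerium 1,2-addition to a ketone: the weakly basic reagent avoids enolisation and retro-aldol, and it attacks the ring face anti to the C2 side chain and the cis ring methyl, so the new tertiary hydroxyl is cis to the side chain (3S).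

Step 5
Reactants: 10 (1S,2R,3S)-2-[(1R,2R)-1-hydroxy-2-(propan-2-yl)but-3-en-1-yl]-1-methyl-3-(prop-1-en-2-yl)cyclopentane-1,3-diol
Product: 11 (1R,2R)-1-[(1R,2S,5S)-2,5-dihydroxy-2-methyl-5-(prop-1-en-2-yl)cyclopentyl]-2-(propan-2-yl)but-3-en-1-yl acetate
Conditions: Ac2O (2 equiv), pyridine, DMAP (10 mol%), CH2Cl2, 0 °C → rt
Reagents that add atoms: acetic anhydride, CC(=O)OC(C)=O
Why: DMAP-catalysed acylation: only the secondary hydroxyl reacts, the two tertiary alcohols stay free, and the tertiary allylic hydroxyl is left as the only directing group for step 7.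

Step 6
Reactants: 11 (1R,2R)-1-[(1R,2S,5S)-2,5-dihydroxy-2-methyl-5-(prop-1-en-2-yl)cyclopentyl]-2-(propan-2-yl)but-3-en-1-yl acetate
Product: 12 (1S,3aS,6R,7R,7aR)-1,3a-dihydroxy-1,4-dimethyl-6-(propan-2-yl)-2,3,3a,6,7,7a-hexahydro-1H-inden-7-yl acetate
Conditions: second-generation Hoveyda–Grubbs catalyst RuCl2(H2IMes)(=CH-C6H4-2-OiPr) (5 mol%), toluene (5 mM), 80 °C
Reagents that add atoms: none
Why: Ring-closing olefin metathesis: loss of ethene joins the isopropenyl and vinyl groups into a cyclohexene with a trisubstituted alkene, the ring fusion is trans because the two arms are trans on the cyclopentane, and no stereocentre is touched.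

Step 7
Reactants: 12 (1S,3aS,6R,7R,7aR)-1,3a-dihydroxy-1,4-dimethyl-6-(propan-2-yl)-2,3,3a,6,7,7a-hexahydro-1H-inden-7-yl acetate
Product: 13 (1S,2R,4R,5R,6R,7R,8S)-1,8-dihydroxy-2,8-dimethyl-5-(propan-2-yl)tricyclo[5.3.0.0^2,4]decan-6-yl acetate
Conditions: Et2Zn (5 equiv), CH2I2 (10 equiv), CH2Cl2, 0 °C → rt
Reagents that add atoms: diiodomethane, ICI
Why: Hydroxyl-directed Simmons–Smith cyclopropanation (Furukawa variant): the zinc alkoxide of the tertiary allylic alcohol delivers the carbenoid to its own face of the alkene, which sets both cyclopropane centres (2R,4R) syn to that hydroxyl.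

Step 8
Reactants: 13 (1S,2R,4R,5R,6R,7R,8S)-1,8-dihydroxy-2,8-dimethyl-5-(propan-2-yl)tricyclo[5.3.0.0^2,4]decan-6-yl acetate; 14 (2Z)-2-methylbut-2-enoic acid (angelic acid)
Product: 15 (3S,3aR,4R,5R,6S)-4-(acetyloxy)-3-hydroxy-3,8-dimethyl-5-(propan-2-yl)-1,2,3,3a,4,5,6,7-octahydroazulen-6-yl (2Z)-2-methylbut-2-enoate
Conditions: 14 (5 equiv), Sc(OTf)3 (5 mol%), 4 Å molecular sieves, CH2Cl2, −20 → 0 °C
Reagents that add atoms: none
Why: Proposed new method: a Lewis-acid-catalysed dehydrative ring-expanding acyloxylation, in which Sc(OTf)3 ionises the tertiary cyclopropylcarbinol at C1, the delocalised cyclopropylcarbinyl cation opens at the internal C2–C4 bond (secondary rather than primary terminus, with relief of bicyclo[4.1.0] strain), and angelic acid captures C4 anti to the breaking bond so that the ester oxygen ends on the face where the cyclopropane CH2 stood (6S) while the tetrasubstituted ring alkene forms as the thermodynamic sink; the closest known reaction type is the acid-catalysed cyclopropylcarbinyl-to-homoallyl rearrangement (ring enlargement of bicyclo[n.1.0]alkan-2-ols, sabinene hydrate to terpinen-4-ol, the stereospecific i-steroid rearrangement), not yet shown with a free α,β-unsaturated carboxylic acid as the only nucleophile on a fused tertiary substrate.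

**Compound list**
1 | methyl (2E)-4-bromobut-2-enoate | COC(=O)/C=C/CBr | starting material
2 | isopropylmagnesium bromide | CC(C)[Mg]Br | starting material
3 | methyl (2R)-2-(propan-2-yl)but-3-enoate | COC(=O)[C@@H](C=C)C(C)C | intermediate
4 | (2R)-2-(propan-2-yl)but-3-enal | O=C[C@@H](C=C)C(C)C | intermediate
5 | 3-methylcyclopent-2-en-1-one | CC1=CC(=O)CC1 | starting material
6 | 2-{[(3R)-3-methyl-3-(4,4,5,5-tetramethyl-1,3,2-dioxaborolan-2-yl)cyclopent-1-en-1-yl]oxy}-4,4,5,5-tetramethyl-1,3,2-dioxaborolane (boron enolate) | C[C@]1(B2OC(C)(C)C(C)(C)O2)CCC(OB3OC(C)(C)C(C)(C)O3)=C1 | intermediate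
7 | (2S,3R)-3-methyl-2-{(1R,2R)-2-(propan-2-yl)-1-[(4,4,5,5-tetramethyl-1,3,2-dioxaborolan-2-yl)oxy]but-3-en-1-yl}-3-(4,4,5,5-tetramethyl-1,3,2-dioxaborolan-2-yl)cyclopentan-1-one (boron aldolate) | O=C1CC[C@](C)(B2OC(C)(C)C(C)(C)O2)[C@H]1[C@H](OB3OC(C)(C)C(C)(C)O3)[C@@H](C=C)C(C)C | intermediate
8 | (2R,3S)-3-hydroxy-2-[(1R,2R)-1-hydroxy-2-(propan-2-yl)but-3-en-1-yl]-3-methylcyclopentan-1-one | O=C1CC[C@](C)(O)[C@H]1[C@H](O)[C@@H](C=C)C(C)C | intermediate
9 | isopropenylmagnesium bromide | C=C(C)[Mg]Br | starting material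
10 | (1S,2R,3S)-2-[(1R,2R)-1-hydroxy-2-(propan-2-yl)but-3-en-1-yl]-1-methyl-3-(prop-1-en-2-yl)cyclopentane-1,3-diol | C=C(C)[C@]1(O)CC[C@](C)(O)[C@H]1[C@H](O)[C@@H](C=C)C(C)C | intermediate
11 | (1R,2R)-1-[(1R,2S,5S)-2,5-dihydroxy-2-methyl-5-(prop-1-en-2-yl)cyclopentyl]-2-(propan-2-yl)but-3-en-1-yl acetate | C=C(C)[C@]1(O)CC[C@](C)(O)[C@H]1[C@H](OC(C)=O)[C@@H](C=C)C(C)C | intermediate
12 | (1S,3aS,6R,7R,7aR)-1,3a-dihydroxy-1,4-dimethyl-6-(propan-2-yl)-2,3,3a,6,7,7a-hexahydro-1H-inden-7-yl acetate | CC1=C[C@@H](C(C)C)[C@@H](OC(C)=O)[C@@H]2[C@@](C)(O)CC[C@@]12O | intermediate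
13 | (1S,2R,4R,5R,6R,7R,8S)-1,8-dihydroxy-2,8-dimethyl-5-(propan-2-yl)tricyclo[5.3.0.0^2,4]decan-6-yl acetate | C[C@]13C[C@@H]3[C@@H](C(C)C)[C@@H](OC(C)=O)[C@@H]2[C@@](C)(O)CC[C@@]12O | intermediate
14 | (2Z)-2-methylbut-2-enoic acid (angelic acid) | C/C=C(/C)C(=O)O | starting material
15 | (3S,3aR,4R,5R,6S)-4-(acetyloxy)-3-hydroxy-3,8-dimethyl-5-(propan-2-yl)-1,2,3,3a,4,5,6,7-octahydroazulen-6-yl (2Z)-2-methylbut-2-enoate | C/C=C(/C)C(=O)O[C@H]1CC(C)=C2CC[C@](C)(O)[C@H]2[C@H](OC(C)=O)[C@@H]1C(C)C | target

**Totals**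
Total step count: 8. Longest linear sequence: 8 steps (1 → 3 → 4 → 8 → 10 → 11 → 12 → 13 → 15).

**Three steps most likely to fail**

Step 8 (the proposed new step). The cation may open at the external cyclopropane bond instead, water may compete with the acid, the neighbouring acetate may take part, or the angelate may isomerise to the tiglate. Fallback with known chemistry, setting out from 13: catalytic HClO4 in acetone/water (4:1, rt) carries out the known hydrolytic cyclopropylcarbinyl-to-homoallyl ring enlargement and gives the homoallylic alcohol (3S,3aR,4R,5R,6S)-3,6-dihydroxy-3,8-dimethyl-5-(propan-2-yl)-1,2,3,3a,4,5,6,7-octahydroazulen-4-yl acetate F1. Separately, 14 is treated with 2,4,6-trichlorobenzoyl chloride and Et3N in toluene to give the mixed anhydride (2Z)-2-methylbut-2-enoic 2,4,6-trichlorobenzoic anhydride F2. Heating F1 with F2 at 80 °C (Yamaguchi-type esterification, which keeps the Z geometry) acylates only the secondary hydroxyl and comes back to the route at 15.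

Step 3. Three stereochemical elements must line up (face anti to boron, syn aldol, Felkin–Anh with isopropyl as the large group), and the aldehyde is prone to conjugation. Fallback setting out from 5: enantioselective nucleophilic epoxidation (aq. H2O2, 9-amino-9-deoxy-epi-quinine with trifluoroacetic acid, dioxane) gives (1S,5S)-5-methyl-6-oxabicyclo[3.1.0]hexan-2-one F3, whose epoxide oxygen becomes the tertiary hydroxyl. SmI2 (2.1 equiv, THF, −78 °C) cleaves the α C–O bond to the regiodefined samarium enolate diiodosamarium (3S)-3-[(diiodosamario)oxy]-3-methylcyclopent-1-en-1-olate F4. This is intercepted by 4 anti to the bulky samarium alkoxide, and buffered work-up comes back to the route at 8. The stereocentre source and the way the enolate is made are both different from the main step.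

Step 2. The aldehyde is volatile, can be over-reduced, and can epimerise or move its alkene into conjugation. Fallback setting out from 3: full reduction with LiAlH4 (Et2O, 0 °C) gives the stable alcohol (2R)-2-(propan-2-yl)but-3-en-1-ol F5, which can be purified and stored. Oxidation with Dess–Martin periodinane (CH2Cl2, NaHCO3, 0 °C) just before use comes back to the route at 4.

**Further compounds**
F1 | step 8 | (3S,3aR,4R,5R,6S)-3,6-dihydroxy-3,8-dimethyl-5-(propan-2-yl)-1,2,3,3a,4,5,6,7-octahydroazulen-4-yl acetate | O[C@H]1CC(C)=C2CC[C@](C)(O)[C@H]2[C@H](OC(C)=O)[C@@H]1C(C)C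
F2 | step 8 | (2Z)-2-methylbut-2-enoic 2,4,6-trichlorobenzoic anhydride | C/C=C(/C)C(=O)OC(=O)c1c(Cl)cc(Cl)cc1Cl
F3 | step 3 | (1S,5S)-5-methyl-6-oxabicyclo[3.1.0]hexan-2-one | O=C1CC[C@]2(C)O[C@H]12
F4 | step 3 | diiodosamarium (3S)-3-[(diiodosamario)oxy]-3-methylcyclopent-1-en-1-olate | C[C@]1(O[Sm](I)I)CCC(O[Sm](I)I)=C1
F5 | step 2 | (2R)-2-(propan-2-yl)but-3-en-1-ol | OC[C@@H](C=C)C(C)C
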